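**Plan**

1. Numbering follows the open-chain C24 acid (C1 = ester carbon, C24 = chain-end methyl). In the target the cyclobutane is C7–C8–C13–C14, ring A is the cyclohexene C8–C13 (C11=C12), the cyclopentane is C5–C9, and ring B is the cyclohexene C2–C5/C9–C10 (C3=C4).
2. Retrosynthesis cuts C5–C9 and C2–C10 first: ring B with its C3=C4 bond is the Diels–Alder adduct of a C2–C5 dienoyl unit and a C9=C10 bond. It then cuts C8–C13 and C7–C14: a cyclobutane cis-fused to a ring A that is then a cyclohexa-1,3-diene (C9=C10, C11=C12), with trans substituents on C7 and C14, is a bicyclo[4.2.0]octa-2,4-diene, the product of 8π then 6π electrocyclisation of a (7E,9Z,11Z,13E)-tetraene.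
3. The open chain is cut at C8–C9 and C12–C13 (two Sonogashira couplings onto a C9–C12 butadiyne, the Z,Z-diene being released by semi-hydrogenation), at C6–C7 (allyl–vinyl Stille coupling) and at C13=C14 (Takai olefination).
4. Forward: the side-chain vinyl iodide is joined to the diyne and then to the trienoyl iodide. Reduction of the diyne starts a one-pot cascade in which the eight-membered ring (C7–C14), then cyclobutane plus ring A (C8–C13), then cyclopentane plus ring B (C5–C9, C2–C10) arise.
5. The relative configuration of all eight ring stereocentres comes from alkene geometry and orbital symmetry: conrotation sets C7/C14 trans, disrotation sets C8/C13 cis, and the tether-bound exo [4+2] of the E,E-diene sets C2, C5, C9 and C10.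
6. Absolute configuration: the cascade has no bias for either helical sense, so an (S)-4-isopropyloxazolidinone on C1 turns the two ring antipodes into diastereomers that are separated on silica. The one with the target ring configuration is carried on and the auxiliary is exchanged for OMe.

Key step: step 13

Remark: no asymmetric induction by the auxiliary in the electrocyclisations is assumed, so step 13 should deliver 23 together with its diastereomer that has all eight ring stereocentres inverted and the same (S)-auxiliary, and at most half of the material is carried on; the auxiliary serves as a covalent resolving handle of known configuration, which also lets the ring configuration of the separated diastereomers be assigned, and either antipode of it would serve.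

**Route**

Step 1
Reactants: 1 undec-10-yn-1-ol
Product: 2 undec-9-yn-1-ol
Conditions: KOtBu (2.5 equiv), DMSO, 23 °C; then dilute HCl
Reagents that add atoms: none
Why: Base-mediated prototropic alkyne isomerisation (through the allene) in KOtBu/DMSO moves the terminal triple bond by one position to the more stable methyl alkyne, and no stereocentre is involved.

Step 2
Reactants: 2 undec-9-yn-1-ol
Product: 3 (E)-undec-9-en-1-ol
Conditions: Li, NH3 (l), THF, −33 °C; then NH4Cl
Reagents that add atoms: none
Why: Dissolving-metal reduction of the internal alkyne passes through the trans vinyl radical anion and so should give only the E alkene that becomes C22=C23.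

Step 3
Reactants: 3 (E)-undec-9-en-1-ol
Product: 4 (E)-undec-9-enal
Conditions: PhI(OAc)2, TEMPO (cat.), CH2Cl2, 23 °C
Reagents that add atoms: none
Why: Oxoammonium (TEMPO/PhI(OAc)2) oxidation takes the primary alcohol to the aldehyde without over-oxidation and does not touch the isolated alkene.

Step 4
Reactants: 4 (E)-undec-9-enal
Product: 5 (1E,10E)-1-iodododeca-1,10-diene
Conditions: CrCl2, CHI3, THF/1,4-dioxane, 0 °C to 23 °C
Reagents that add atoms: iodoform, IC(I)I
Why: Takai olefination with the gem-dichromium reagent from CHI3 and CrCl2 converts the unbranched aldehyde into the (E)-vinyl iodide, which fixes C13=C14 as E.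

Step 5
Reactants: 6 1,4-bis(trimethylsilyl)buta-1,3-diyne
Product: 8 buta-1,3-diyn-1-yl(trimethyl)silane, via lithium acetylide 7 (not isolated)
Conditions: MeLi·LiBr (1 equiv), Et2O, 0 °C to 23 °C; then H2O; kept as Et2O solution
Reagents that add atoms: none
Why: Monodesilylation of the bis-silyl diyne by methyl attack at one silicon stops after the first C–Si cleavage because the acetylide formed deactivates the second silicon, and protonation gives the terminal diyne.

Step 6
Reactants: 5 (1E,10E)-1-iodododeca-1,10-diene; 8 buta-1,3-diyn-1-yl(trimethyl)silane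
Product: 9 [(5E,14E)-hexadeca-5,14-dien-1,3-diyn-1-yl]trimethylsilane
Conditions: PdCl2(PPh3)2 (cat.), CuI (cat.), Et3N, THF, 23 °C
Reagents that add atoms: none
Why: Sonogashira coupling of a vinyl iodide with a terminal alkyne joins C12 to C13 with retention of the E geometry.

Step 7
Reactants: 9 [(5E,14E)-hexadeca-5,14-dien-1,3-diyn-1-yl]trimethylsilane
Product: 10 (5E,14E)-hexadeca-5,14-dien-1,3-diyne
Conditions: K2CO3 (cat.), MeOH/THF, 0 °C; used at once in solution
Reagents that add atoms: none
Why: Base-catalysed methanolysis of the alkynyl C–Si bond frees the terminal diyne under conditions that the two E alkenes tolerate.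

Step 8
Reactants: 11 (S)-4-isopropyloxazolidin-2-one; 12 (2E,4E)-hexa-2,4-dienoyl chloride (sorboyl chloride)
Product: 14 (S)-3-[(2E,4E)-hexa-2,4-dienoyl]-4-isopropyloxazolidin-2-one, via lithium oxazolidinide 13 (not isolated)
Conditions: n-BuLi, THF, −78 °C; then 12, −78 °C to 0 °C
Reagents that add atoms: none
Why: N-Acylation of the lithiated oxazolidinone by the acid chloride installs the auxiliary of fixed S configuration without touching the E,E-diene.

Step 9
Reactants: 14 (S)-3-[(2E,4E)-hexa-2,4-dienoyl]-4-isopropyloxazolidin-2-one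
Product: 15 (S)-3-[(2E,4E)-6-bromohexa-2,4-dienoyl]-4-isopropyloxazolidin-2-one
Conditions: NBS, AIBN (cat.), PhCF3, 85 °C
Reagents that add atoms: N-bromosuccinimide, O=C1CCC(=O)N1Br
Why: Wohl–Ziegler bromination goes through the pentadienyl radical, which should take up bromine at the terminal C6 so that the conjugated E,E-dienoyl system is kept, as is known for sorbate esters.

Step 10
Reactants: 15 (S)-3-[(2E,4E)-6-bromohexa-2,4-dienoyl]-4-isopropyloxazolidin-2-one; 16 (E)-1,2-bis(tributylstannyl)ethene
Product: 17 (S)-4-isopropyl-3-[(2E,4E,7E)-8-(tributylstannyl)octa-2,4,7-trienoyl]oxazolidin-2-one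
Conditions: Pd2(dba)3 (cat.), AsPh3, THF, 50 °C; 16 in excess
Reagents that add atoms: none
Why: Stille allyl–vinyl coupling: the pentadienyl palladium intermediate from 15 should couple at its terminal carbon C6 with one stannyl end of 16 (retention at the vinyl carbon), which forms C6–C7 and leaves the E-vinylstannane for the next step.

Step 11
Reactants: 17 (S)-4-isopropyl-3-[(2E,4E,7E)-8-(tributylstannyl)octa-2,4,7-trienoyl]oxazolidin-2-one
Product: 18 (S)-3-[(2E,4E,7E)-8-iodoocta-2,4,7-trienoyl]-4-isopropyloxazolidin-2-one
Conditions: I2, CH2Cl2, 0 °C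
Reagents that add atoms: iodine, II
Why: Iododestannylation is an ipso electrophilic substitution at the vinyl carbon and proceeds with retention, so C7=C8 stays E.

Step 12
Reactants: 18 (S)-3-[(2E,4E,7E)-8-iodoocta-2,4,7-trienoyl]-4-isopropyloxazolidin-2-one; 10 (5E,14E)-hexadeca-5,14-dien-1,3-diyne
Product: 19 (S)-4-isopropyl-3-[(2E,4E,7E,13E,22E)-tetracosa-2,4,7,13,22-pentaen-9,11-diynoyl]oxazolidin-2-one
Conditions: Pd(PPh3)4 (cat.), CuI (cat.), Et3N, THF (degassed), 0 °C to 23 °C
Reagents that add atoms: none
Why: Sonogashira coupling forms C8–C9 with retention of the E geometry under amine conditions too weakly basic to deprotonate the doubly allylic C6H2 group.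

Step 13
Reactants: 19 (S)-4-isopropyl-3-[(2E,4E,7E,13E,22E)-tetracosa-2,4,7,13,22-pentaen-9,11-diynoyl]oxazolidin-2-one
Product: 23 tetracyclic N-acyl oxazolidinone with the ring configuration of the target, via heptaenoyl imide 20 (not isolated), via cyclooctatriene 21 (not isolated), via bicyclooctadiene 22 (not isolated)
Conditions: H2 (1 atm), Pd/CaCO3 poisoned with Pb(OAc)2 (Lindlar catalyst), quinoline, CH2Cl2, 23 °C, to uptake of 2 equiv; filter; then PhMe (high dilution), BHT, 105 °C; SiO2 chromatography
Reagents that add atoms: none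
Why: cis-Semi-hydrogenation of both alkynes of 19 releases the (7E,9Z,11Z,13E)-tetraene 20, which should undergo thermal conrotatory 8π electrocyclisation (C7–C14) to cyclooctatriene 21, disrotatory 6π electrocyclisation (C8–C13) to bicyclo[4.2.0]octadiene 22 and, on heating, an intramolecular Diels–Alder reaction of the C2–C5 dienoyl unit with C9=C10 (bonds C5–C9 and C2–C10). The closest known reaction type is the thermal 8π/6π electrocyclisation cascade of (E,Z,Z,E)-tetraenes to bicyclo[4.2.0]octa-2,4-dienes followed by an intramolecular [4+2] cycloaddition onto the ring diene. The eight-membered ring closes by 8π conrotation, the cyclobutane and ring A close together by 6π disrotation of the C8–C13 triene, and the cyclopentane and ring B close together by a [4+2] cycloaddition through the three-atom tether C6–C7–C8. C7/C14 become trans because the E,E termini rotate in the same sense; C8/C13 become cis by disrotation, and since either disrotatory sense is reversible through 21, material drains through the sense that places the C7 chain endo (decenyl exo), the only one that can cyclise further; C5, C9 and C10 follow from suprafacial addition to the ring face that the C7 tether reaches, in the exo orientation (ring A away from C3–C4) that this short tether imposes, and C2 follows from the E geometry of C2=C3. The step needs periselectivity (the dienoyl unit as 4π partner, not the ring A diene adding to C4=C5), which the pairing of an electron-poor acyl diene with the electron-rich cis C9=C10 bond and the reach of the endo CH2 tether are expected to favour, and it needs chemoselective alkyne reduction, which the poisoned catalyst and the fast removal of 20 by cyclisation support. The helical sense of the 8π step is not controlled, so 23 should form together with the diastereomer in which all eight ring stereocentres are inverted, and the auxiliary next to C2 should allow 23 to be separated from it on silica.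

Step 14
Reactants: 23 tetracyclic N-acyl oxazolidinone with the ring configuration of the target
Product: 25 tetracyclic carboxylic acid (free acid of the target), via peroxy acid 24 (not isolated)
Conditions: LiOH, H2O2, THF/H2O, 0 °C; then Na2SO3; then dilute HCl to pH 3
Reagents that add atoms: hydrogen peroxide, OO
Why: Hydroperoxide cleavage of the N-acyl oxazolidinone attacks the exocyclic carbonyl selectively and, being weakly basic at 0 °C, should leave the allylic C2–H and the C3=C4 position untouched, with sulfite reducing the peroxy acid 24.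

Step 15
Reactants: 25 tetracyclic carboxylic acid (free acid of the target)
Product: 26 methyl ester CNP0133550.1 (target)
Conditions: TMSCHN2, PhMe/MeOH, 0 °C to 23 °C
Reagents that add atoms: (trimethylsilyl)diazomethane, C[Si](C)(C)C=[N+]=[N-]
Why: Esterification with TMSCHN2 in the presence of MeOH (protonation of the diazoalkane, then O-alkylation of the carboxylate) is neutral, so C2 is not epimerised and the target 26 results.

**Compound list**

1 | undec-10-yn-1-ol | C#CCCCCCCCCCO | starting material
2 | undec-9-yn-1-ol | CC#CCCCCCCCCO | intermediate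
3 | (E)-undec-9-en-1-ol | C/C=C/CCCCCCCCO | intermediate
4 | (E)-undec-9-enal | C/C=C/CCCCCCCC=O | intermediate
5 | (1E,10E)-1-iodododeca-1,10-diene | C/C=C/CCCCCCC/C=C/I | intermediate
6 | 1,4-bis(trimethylsilyl)buta-1,3-diyne | C[Si](C)(C)C#CC#C[Si](C)(C)C | starting material
7 | lithium 4-(trimethylsilyl)buta-1,3-diyn-1-ide | [Li]C#CC#C[Si](C)(C)C | intermediate
8 | buta-1,3-diyn-1-yl(trimethyl)silane | C#CC#C[Si](C)(C)C | intermediate
9 | [(5E,14E)-hexadeca-5,14-dien-1,3-diyn-1-yl]trimethylsilane | C/C=C/CCCCCCC/C=C/C#CC#C[Si](C)(C)C | intermediate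
10 | (5E,14E)-hexadeca-5,14-dien-1,3-diyne | C/C=C/CCCCCCC/C=C/C#CC#C | intermediate
11 | (S)-4-isopropyloxazolidin-2-one | CC(C)[C@H]1COC(=O)N1 | starting material
12 | (2E,4E)-hexa-2,4-dienoyl chloride | C/C=C/C=C/C(=O)Cl | starting material
13 | N-lithio-(S)-4-isopropyloxazolidin-2-one | CC(C)[C@H]1COC(=O)N1[Li] | intermediate
14 | (S)-3-[(2E,4E)-hexa-2,4-dienoyl]-4-isopropyloxazolidin-2-one | CC(C)[C@H]1COC(=O)N1C(=O)/C=C/C=C/C | intermediate
15 | (S)-3-[(2E,4E)-6-bromohexa-2,4-dienoyl]-4-isopropyloxazolidin-2-one | CC(C)[C@H]1COC(=O)N1C(=O)/C=C/C=C/CBr | intermediate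
16 | (E)-1,2-bis(tributylstannyl)ethene | CCCC[Sn](CCCC)(CCCC)/C=C/[Sn](CCCC)(CCCC)CCCC | starting material
17 | (S)-4-isopropyl-3-[(2E,4E,7E)-8-(tributylstannyl)octa-2,4,7-trienoyl]oxazolidin-2-one | CC(C)[C@H]1COC(=O)N1C(=O)/C=C/C=C/C/C=C/[Sn](CCCC)(CCCC)CCCC | intermediate
18 | (S)-3-[(2E,4E,7E)-8-iodoocta-2,4,7-trienoyl]-4-isopropyloxazolidin-2-one | CC(C)[C@H]1COC(=O)N1C(=O)/C=C/C=C/C/C=C/I | intermediate
19 | (S)-4-isopropyl-3-[(2E,4E,7E,13E,22E)-tetracosa-2,4,7,13,22-pentaen-9,11-diynoyl]oxazolidin-2-one | CC(C)[C@H]1COC(=O)N1C(=O)/C=C/C=C/C/C=C/C#CC#C/C=C/CCCCCCC/C=C/C | intermediate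
20 | (S)-4-isopropyl-3-[(2E,4E,7E,9Z,11Z,13E,22E)-tetracosa-2,4,7,9,11,13,22-heptaenoyl]oxazolidin-2-one | CC(C)[C@H]1COC(=O)N1C(=O)/C=C/C=C/C/C=C/C=C\C=C/C=C/CCCCCCC/C=C/C | intermediate
21 | trans-7,8-disubstituted cycloocta-1,3,5-triene: C14 carries the (E)-dec-8-enyl chain, C7 the (2E,4E)-dienoyl imide chain through C6H2; C7 and C14 configured as in 26 | C/C=C/CCCCCCC[C@@H]1/C=C\C=C/C=C\[C@H]1C/C=C/C=C/C(=O)N1C(=O)OC[C@@H]1C(C)C | intermediate
22 | cis-fused bicyclo[4.2.0]octa-2,4-diene: C7 chain (CH2-dienoyl imide) endo, decenyl on C14 exo and trans to it; C7, C8, C13, C14 configured as in 26 | C/C=C/CCCCCCC[C@@H]1[C@H]2C=CC=C[C@H]2[C@H]1C/C=C/C=C/C(=O)N1C(=O)OC[C@@H]1C(C)C | intermediate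
23 | tetracyclic N-acyl (S)-4-isopropyloxazolidinone, all eight ring stereocentres as in 26 | C/C=C/CCCCCCC[C@@H]1[C@H]2C=C[C@@H]3[C@@H]4[C@H]2[C@H]1C[C@H]4C=C[C@H]3C(=O)N1C(=O)OC[C@@H]1C(C)C | intermediate
24 | peroxy acid of 25 | C/C=C/CCCCCCC[C@@H]1[C@H]2C=C[C@@H]3[C@@H]4[C@H]2[C@H]1C[C@H]4C=C[C@H]3C(=O)OO | intermediate
25 | tetracyclic carboxylic acid, ring configuration as in 26 | C/C=C/CCCCCCC[C@@H]1[C@H]2C=C[C@@H]3[C@@H]4[C@H]2[C@H]1C[C@H]4C=C[C@H]3C(=O)O | intermediate
26 | methyl ester CNP0133550.1: (E)-dec-8-enyl on cyclobutane carbon C14, CO2Me on C2 of ring B | C/C=C/CCCCCCC[C@@H]1[C@H]2C=C[C@@H]3[C@@H]4[C@H]2[C@H]1C[C@H]4C=C[C@H]3C(=O)OC | target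

**Count**

Total steps: 15. Longest linear sequence: 10 steps (1, 2, 3, 4, 6, 7, 12, 13, 14, 15).

**Steps most likely to fail**

Step 13. The semi-hydrogenation may over-reduce the diyne or stop at the enyne, and any loss of the Z,Z geometry stops both electrocyclisations. Later in the same pot the ring A diene may add to C4=C5 instead, which would give a bicyclo[2.2.2]octene isomer to be removed on silica. The fallback builds the tetraene without hydrogen by a Stille union at C10–C11 of two Z-configured halves; it sets out from 4 and 18 and comes back at 20. Wittig reaction of 4 with Ph3P=CHCHO (PhMe, 80 °C) should give (2E,11E)-trideca-2,11-dienal F1, and Stork–Zhao olefination of this (Ph3PCH2I iodide, NaHMDS, THF/DMPU, −78 °C) should give (1Z,3E,12E)-1-iodotetradeca-1,3,12-triene F2. Iodide 18 is coupled once (Pd2(dba)3, AsPh3, NMP, 23 °C) with an excess of (Z)-1,2-bis(tributylstannyl)ethene F3, itself made from acetylene and Bu3SnSnBu3 with Pd(PPh3)4, which should give (S)-4-isopropyl-3-[(2E,4E,7E,9Z)-10-(tributylstannyl)deca-2,4,7,9-tetraenoyl]oxazolidin-2-one F4. Stille coupling of F2 with F4 (PdCl2(MeCN)2, DMF, 23 °C) forms C10–C11 with retention at both Z-vinyl carbons and gives heptaenoyl imide 20 directly, which then runs through 21 and 22 and, after heating in PhMe, to 23 as in step 13.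

Step 10. The pentadienyl palladium intermediate may couple at its internal carbon C4 instead of C6, the skipped C6H2 pattern may slip into conjugation, and 16 may couple at both ends. The fallback forms C4=C5 by olefination instead; it sets out from 11 (as its lithium salt 13) and comes back at 18, so that 14 to 17 are not needed. Acylation of 13 with crotonyl chloride should give (S)-3-[(E)-but-2-enoyl]-4-isopropyloxazolidin-2-one F5, Wohl–Ziegler bromination (NBS, AIBN, PhCF3, 85 °C) should give (S)-3-[(E)-4-bromobut-2-enoyl]-4-isopropyloxazolidin-2-one F6, and Michaelis–Arbuzov reaction with P(OEt)3 (100 °C) should give (S)-3-[(E)-4-(diethoxyphosphoryl)but-2-enoyl]-4-isopropyloxazolidin-2-one F7. But-3-yn-1-ol is hydrozirconated (Cp2Zr(H)Cl, 2 equiv, THF) and iodinated (I2) to (E)-4-iodobut-3-en-1-ol F8, then oxidised (Dess–Martin periodinane, NaHCO3, CH2Cl2, 0 °C) to (E)-4-iodobut-3-enal F9, used cold and at once. Vinylogous Horner–Wadsworth–Emmons reaction of lithiated F7 (LiHMDS, THF, −78 °C) with F9 forms C4=C5 with E geometry and gives 18.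

Step 14. The basic peroxide medium may epimerise C2 or move C3=C4 into conjugation with the acyl group. The fallback removes the auxiliary by reduction and returns to the acid by non-basic oxidations; it sets out from 23 and comes back at 25. Reduction (LiBH4, H2O, Et2O, 0 °C) should give the C1 primary alcohol F10 and return 11, buffered Dess–Martin oxidation should give the C1 aldehyde F11, and Pinnick oxidation (NaClO2, NaH2PO4, 2-methylbut-2-ene, tBuOH/H2O) should give acid 25.

**Further compounds**

F1 | step 13 | (2E,11E)-trideca-2,11-dienal | C/C=C/CCCCCCC/C=C/C=O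
F2 | step 13 | (1Z,3E,12E)-1-iodotetradeca-1,3,12-triene | C/C=C/CCCCCCC/C=C/C=C\I
F3 | step 13 | (Z)-1,2-bis(tributylstannyl)ethene | CCCC[Sn](CCCC)(CCCC)/C=C\[Sn](CCCC)(CCCC)CCCC
F4 | step 13 | (S)-4-isopropyl-3-[(2E,4E,7E,9Z)-10-(tributylstannyl)deca-2,4,7,9-tetraenoyl]oxazolidin-2-one | CC(C)[C@H]1COC(=O)N1C(=O)/C=C/C=C/C/C=C/C=C\[Sn](CCCC)(CCCC)CCCC
F5 | step 10 | (S)-3-[(E)-but-2-enoyl]-4-isopropyloxazolidin-2-one | CC(C)[C@H]1COC(=O)N1C(=O)/C=C/C
F6 | step 10 | (S)-3-[(E)-4-bromobut-2-enoyl]-4-isopropyloxazolidin-2-one | CC(C)[C@H]1COC(=O)N1C(=O)/C=C/CBr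
F7 | step 10 | (S)-3-[(E)-4-(diethoxyphosphoryl)but-2-enoyl]-4-isopropyloxazolidin-2-one | CC(C)[C@H]1COC(=O)N1C(=O)/C=C/CP(=O)(OCC)OCC
F8 | step 10 | (E)-4-iodobut-3-en-1-ol | OCC/C=C/I
F9 | step 10 | (E)-4-iodobut-3-enal | O=CC/C=C/I
F10 | step 14 | C1 primary alcohol with the ring configuration of 26 | C/C=C/CCCCCCC[C@@H]1[C@H]2C=C[C@@H]3[C@@H]4[C@H]2[C@H]1C[C@H]4C=C[C@H]3CO
F11 | step 14 | C1 aldehyde with the ring configuration of 26 | C/C=C/CCCCCCC[C@@H]1[C@H]2C=C[C@@H]3[C@@H]4[C@H]2[C@H]1C[C@H]4C=C[C@H]3C=O
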